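## Retrosynthetic overview

1. Aryl bromide 1 and (E)-propenyl boronate 2 are what remains after cutting the aryl–alkenyl C–C bond of (E)-isoelemicin 3 (Suzuki coupling, made first).
2. Alkene 3 and catechol aldehyde 4 are what remains, by way of the open-chain selenide 5, after cutting both C–O bonds of the dioxane ring of benzodioxane aldehyde 6 (O4–C3 benzylic, then O1–C2). One enantioselective syn-dioxygenative annulation sets both stereocentres.
3. Aldehyde 6 is what remains after cutting the enal C=C bond of target 7 (Wittig two-carbon homologation, made last).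
4. Ring order: both benzene rings are bought; the 1,4-dioxane ring is the only ring built (step 2).

In step 2, whichever antipode of the C2-symmetric diselenide catalyst, bis[2-(1-methoxyethyl)phenyl] diselenide (COC(C)c1ccccc1[Se][Se]c1ccccc1C(C)OC), gives the (2S,3S) series is taken; the two are equally accessible, and the sense is checked once against material from the fallback to step 2.

## Route

Step 1
Reactants: 1 5-bromo-1,2,3-trimethoxybenzene; 2 (E)-4,4,5,5-tetramethyl-2-(prop-1-en-1-yl)-1,3,2-dioxaborolane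
Product: 3 (E)-1,2,3-trimethoxy-5-(prop-1-en-1-yl)benzene
Conditions: PdCl2(dppf) (2 mol %; dppf = 1,1'-bis(diphenylphosphino)ferrocene), K2CO3 (3 equiv), 1,4-dioxane/H2O 4:1, 85 °C
Reagents that add atoms: none
Why: Suzuki–Miyaura coupling of an aryl bromide with an alkenyl boronate is stereoretentive, so the E geometry bought with 2 is carried unchanged into 3.

Step 2
Reactants: 3 (E)-1,2,3-trimethoxy-5-(prop-1-en-1-yl)benzene; 4 3,4-dihydroxy-5-methoxybenzaldehyde
Product: 6 (2S,3S)-8-methoxy-2-methyl-3-(3,4,5-trimethoxyphenyl)-2,3-dihydro-1,4-benzodioxine-6-carbaldehyde, via anti-aryloxy selenide 5 (not isolated)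
Conditions: bis[2-(1-methoxyethyl)phenyl] diselenide (10 mol %; the enantiomer that delivers the (2S,3S) product), 1-fluoro-2,4,6-trimethylpyridinium tetrafluoroborate (1.3 equiv), NaF (3 equiv), 4 Å MS, MeCN, 0 → 23 °C
Reagents that add atoms: none
Why: Proposed new method: the chiral ArSe+ electrophile (from the diselenide and the N–F oxidant) and the neutral 3-OH of 4 (the more nucleophilic hydroxyl: meta to CHO, unhindered, not a hydrogen-bond acceptor) add anti across one face of 3 in a seleniranium-type opening at the benzylic carbon to give 5 (O4–C3 bond, C3 set S); the N–F reagent then oxidises the divalent selenium of 5 to tetravalent selenium, a leaving group that the ortho, acidic 4-OH displaces by 6-exo SN2 with inversion (O1–C2 bond, C2 set S), so net syn-dioxygenation of the E-alkene gives the trans-(2S,3S) ring and returns the catalyst; the closest known reaction type is the chiral diselenide-catalysed enantioselective syn-diamination and syn-oxyamination of trans-alkenes with tethered N,N- and N,O-bis-nucleophiles under N-fluoropyridinium oxidation, here carried over to a catechol as O,O-bis-nucleophile to close a six-membered ring.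

Step 3
Reactants: 6 (2S,3S)-8-methoxy-2-methyl-3-(3,4,5-trimethoxyphenyl)-2,3-dihydro-1,4-benzodioxine-6-carbaldehyde
Product: 7 (2E)-3-[(2S,3S)-8-methoxy-2-methyl-3-(3,4,5-trimethoxyphenyl)-2,3-dihydro-1,4-benzodioxin-6-yl]prop-2-enal
Conditions: Ph3P=CHCHO (1.2 equiv), toluene, 85 °C
Reagents that add atoms: (triphenylphosphoranylidene)acetaldehyde, O=CC=P(c1ccccc1)(c1ccccc1)c1ccccc1
Why: Wittig olefination with a formyl-stabilised ylide gives the E-enal under thermodynamic control and touches neither stereocentre nor the ring ethers.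

## Compound list

1 | 5-bromo-1,2,3-trimethoxybenzene | COc1cc(Br)cc(OC)c1OC | starting material
2 | (E)-4,4,5,5-tetramethyl-2-(prop-1-en-1-yl)-1,3,2-dioxaborolane | C/C=C/B1OC(C)(C)C(C)(C)O1 | starting material
3 | (E)-1,2,3-trimethoxy-5-(prop-1-en-1-yl)benzene ((E)-isoelemicin) | C/C=C/c1cc(OC)c(OC)c(OC)c1 | intermediate
4 | 3,4-dihydroxy-5-methoxybenzaldehyde (5-hydroxyvanillin) | COc1cc(C=O)cc(O)c1O | starting material
5 | 4-hydroxy-3-methoxy-5-{[(1S,2R)-2-{[2-(1-methoxyethyl)phenyl]selanyl}-1-(3,4,5-trimethoxyphenyl)propyl]oxy}benzaldehyde (anti-aryloxy selenide; the catalyst's 1-methoxyethyl group is drawn without its configuration throughout) | C[C@@H]([Se]c1ccccc1C(C)OC)[C@@H](Oc1cc(C=O)cc(OC)c1O)c1cc(OC)c(OC)c(OC)c1 | intermediate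
6 | (2S,3S)-8-methoxy-2-methyl-3-(3,4,5-trimethoxyphenyl)-2,3-dihydro-1,4-benzodioxine-6-carbaldehyde | COc1cc([C@@H]2Oc3cc(C=O)cc(OC)c3O[C@H]2C)cc(OC)c1OC | intermediate
7 | (2E)-3-[(2S,3S)-8-methoxy-2-methyl-3-(3,4,5-trimethoxyphenyl)-2,3-dihydro-1,4-benzodioxin-6-yl]prop-2-enal | COc1cc([C@@H]2Oc3cc(/C=C/C=O)cc(OC)c3O[C@H]2C)cc(OC)c1OC | target

## Count and risks

Total step count: 3. Longest linear sequence: 3 steps (1 → 3 → 6 → 7).

**Step 2 (the proposed new annulation) is the most likely to fail.** The failure modes are: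
- first attack by the 4-OH instead of the 3-OH, which gives the regioisomeric benzodioxane;
- loss of the tetravalent selenium by elimination to an allyl aryl ether, or by 1,2-aryl shift to a catechol acetal, instead of six-ring closure;
- oxidation of 4 to its o-quinone;
- modest enantioselectivity with an electron-rich styrene.

The fallback uses known chemistry, sets out from 3 (with 4) and comes back at 6. Shi epoxidation of 3 (D-fructose-derived Shi ketone 30 mol %, Oxone (2KHSO5·KHSO4·K2SO4), K2CO3, MeCN/dimethoxymethane/aqueous buffer, 0 °C) gives (2R,3R)-2-methyl-3-(3,4,5-trimethoxyphenyl)oxirane F1. The dianion of 4 (NaH 2.2 equiv, DMSO, then 60 °C), whose 3-oxide is the more nucleophilic site, opens F1 at the benzylic carbon with inversion to give 4-hydroxy-3-{[(1S,2R)-2-hydroxy-1-(3,4,5-trimethoxyphenyl)propyl]oxy}-5-methoxybenzaldehyde F2. Intramolecular Mitsunobu etherification (PPh3, diisopropyl azodicarboxylate, THF, 0 → 23 °C) of the acidic 4-OH onto the secondary carbinol, again with inversion, closes the ring to 6. Two inversions on the (R,R)-epoxide give the same trans-(2S,3S) aldehyde, and this material also fixes which catalyst antipode step 2 needs.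

**Step 3 (Wittig) is the second risk.** The product enal can react again with the ylide to give the dienal, and the electron-rich aldehyde may react slowly. The fallback sets out from 6 and comes back at 7. Horner–Wadsworth–Emmons olefination with triethyl phosphonoacetate (NaH, THF, 0 °C) gives ethyl (2E)-3-[(2S,3S)-8-methoxy-2-methyl-3-(3,4,5-trimethoxyphenyl)-2,3-dihydro-1,4-benzodioxin-6-yl]prop-2-enoate F3. Reduction with i-Bu2AlH (2.2 equiv, CH2Cl2, −78 °C) gives (2E)-3-[(2S,3S)-8-methoxy-2-methyl-3-(3,4,5-trimethoxyphenyl)-2,3-dihydro-1,4-benzodioxin-6-yl]prop-2-en-1-ol F4. MnO2 (CH2Cl2, 23 °C) oxidises the allylic alcohol to 7.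

**Step 1 (Suzuki) is the third risk.** Protodeboronation of 2 or partial loss of E geometry would carry Z-alkene, and hence cis-benzodioxane, forward. The fallback sets out from 1 and comes back at 3. Magnesium insertion (Mg, THF, reflux) gives (3,4,5-trimethoxyphenyl)magnesium bromide F5. Addition to propanal (0 °C, dilute HCl quench) gives racemic 1-(3,4,5-trimethoxyphenyl)propan-1-ol F6. Acid-catalysed dehydration (p-TsOH·H2O 5 mol %, toluene, Dean–Stark, 110 °C) gives 3, with the conjugated E-alkene favoured thermodynamically; residual Z isomer is removed on AgNO3-impregnated silica.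

## Further compounds

F1 | step 2 | (2R,3R)-2-methyl-3-(3,4,5-trimethoxyphenyl)oxirane | C[C@H]1O[C@@H]1c1cc(OC)c(OC)c(OC)c1
F2 | step 2 | 4-hydroxy-3-{[(1S,2R)-2-hydroxy-1-(3,4,5-trimethoxyphenyl)propyl]oxy}-5-methoxybenzaldehyde | C[C@@H](O)[C@@H](Oc1cc(C=O)cc(OC)c1O)c1cc(OC)c(OC)c(OC)c1
F3 | step 3 | ethyl (2E)-3-[(2S,3S)-8-methoxy-2-methyl-3-(3,4,5-trimethoxyphenyl)-2,3-dihydro-1,4-benzodioxin-6-yl]prop-2-enoate | COc1cc([C@@H]2Oc3cc(/C=C/C(=O)OCC)cc(OC)c3O[C@H]2C)cc(OC)c1OC
F4 | step 3 | (2E)-3-[(2S,3S)-8-methoxy-2-methyl-3-(3,4,5-trimethoxyphenyl)-2,3-dihydro-1,4-benzodioxin-6-yl]prop-2-en-1-ol | COc1cc([C@@H]2Oc3cc(/C=C/CO)cc(OC)c3O[C@H]2C)cc(OC)c1OC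
F5 | step 1 | (3,4,5-trimethoxyphenyl)magnesium bromide | COc1cc([Mg]Br)cc(OC)c1OC
F6 | step 1 | 1-(3,4,5-trimethoxyphenyl)propan-1-ol (racemic) | CCC(O)c1cc(OC)c(OC)c(OC)c1
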